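The route rests on cutting the O1–C5 bond of the tetrahydrofuran ring and reading C5 (the ring CH2) and C4 (the carbon carrying the guaiacylmethyl group) as the two carbons of a former terminal alkyne. In the key step a cationic gold catalyst makes the benzylic ether oxygen of an acyclic homopropargylic ether attack the terminal alkyne carbon (5-endo-dig), while the electron-rich 4-oxybenzyl group parked on that same oxygen shifts to C4. One operation thus closes the ring and installs the C4 benzyl group; hydrogenation then sets C4 cis to the C3 arm. The precursor is the anti-configured 4-(benzyloxy)-3-methoxybenzyl ether of a 1-aryl-2-(silyloxymethyl)but-3-yn-1-ol.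

Key step: step 9

Remark: ring atoms are numbered O1, C2 (syringyl), C3 (CH2O arm), C4 (guaiacylmethyl), C5 (CH2); the target is read as (2S,3R,4R); compounds 1, 6, 10 and 17 are taken as commercial.

Step 1
Reactants: 1 (R)-2,2-dimethyl-1,3-dioxolane-4-carbaldehyde
Product: 2 (S)-4-ethynyl-2,2-dimethyl-1,3-dioxolane
Conditions: dimethyl (1-diazo-2-oxopropyl)phosphonate, K2CO3, MeOH, 0 °C to rt
Reagents that add atoms: dimethyl (1-diazo-2-oxopropyl)phosphonate, CC(=O)C(=[N+]=[N-])P(=O)(OC)OC
Why: Seyferth–Gilbert homologation in its Ohira–Bestmann form should turn the aldehyde into the terminal alkyne under mild carbonate conditions that leave the adjacent stereocentre untouched (the descriptor changes from R to S only through the priority rules).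

Step 2
Reactants: 2 (S)-4-ethynyl-2,2-dimethyl-1,3-dioxolane
Product: 3 (S)-but-3-yne-1,2-diol
Conditions: 1 M aq. HCl, THF, rt
Reagents that add atoms: none
Why: Acid-catalysed acetal hydrolysis should release the diol without touching the stereocentre.

Step 3
Reactants: 3 (S)-but-3-yne-1,2-diol
Product: 4 (S)-1-[(tert-butyldiphenylsilyl)oxy]but-3-yn-2-ol
Conditions: TBDPSCl, imidazole, CH2Cl2, 0 °C
Reagents that add atoms: tert-butyl(chloro)diphenylsilane (TBDPSCl), CC(C)(C)[Si](Cl)(c1ccccc1)c1ccccc1
Why: Silyl ether formation with the bulky chlorosilane should be selective for the primary hydroxyl of the 1,2-diol.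

Step 4
Reactants: 4 (S)-1-[(tert-butyldiphenylsilyl)oxy]but-3-yn-2-ol
Product: 5 (S)-1-[(tert-butyldiphenylsilyl)oxy]but-3-yn-2-yl methanesulfonate
Conditions: MsCl, Et3N, CH2Cl2, −78 to 0 °C
Reagents that add atoms: methanesulfonyl chloride (MsCl), CS(=O)(=O)Cl
Why: Sulfonylation of the secondary propargylic alcohol should proceed with retention, since the C–O bond is not broken.

Step 5
Reactants: 6 syringaldehyde (4-hydroxy-3,5-dimethoxybenzaldehyde)
Product: 7 benzyl 4-formyl-2,6-dimethoxyphenyl carbonate
Conditions: CbzCl, Et3N, DMAP (cat.), CH2Cl2, 0 °C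
Reagents that add atoms: benzyl chloroformate (CbzCl), O=C(Cl)OCc1ccccc1
Why: Acylation of the phenol should give an aryl benzyl carbonate that makes the syringyl ring electron-poor for steps 8 and 9 and is later removed by hydrogenolysis.

Step 6
Reactants: 5 (S)-1-[(tert-butyldiphenylsilyl)oxy]but-3-yn-2-yl methanesulfonate; 7 benzyl 4-formyl-2,6-dimethoxyphenyl carbonate
Product: 9 benzyl 4-[(1S,2R)-2-{[(tert-butyldiphenylsilyl)oxy]methyl}-1-hydroxybut-3-yn-1-yl]-2,6-dimethoxyphenyl carbonate, via (P)-allenyl(ethyl)zinc reagent 8 (not isolated)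
Conditions: Pd(OAc)2 (5 mol%), PPh3 (5 mol%), Et2Zn, THF, −78 to −20 °C
Reagents that add atoms: none
Why: In this Marshall–Tamaru propargylation zerovalent palladium should displace the mesylate anti (SN2') to an allenylpalladium that transmetallates with retention to allenylzinc 8, which adds to the aldehyde through a cyclic SE2' transition state, so that the axial chirality of the reagent sets C2 (R) and the chair-like arrangement with the aryl group turned away from the allenyl substituent sets C1 (S), the anti diastereomer.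

Step 7
Reactants: 10 4-(benzyloxy)-3-methoxybenzyl alcohol
Product: 11 4-(benzyloxy)-3-methoxybenzyl 2,2,2-trichloroacetimidate
Conditions: Cl3CCN, DBU (cat.), CH2Cl2, 0 °C
Reagents that add atoms: trichloroacetonitrile, ClC(Cl)(Cl)C#N
Why: Base-catalysed addition of the alcohol to the nitrile should give the imidate, the standard acid-activated benzyl donor.

Step 8
Reactants: 9 benzyl 4-[(1S,2R)-2-{[(tert-butyldiphenylsilyl)oxy]methyl}-1-hydroxybut-3-yn-1-yl]-2,6-dimethoxyphenyl carbonate; 11 4-(benzyloxy)-3-methoxybenzyl 2,2,2-trichloroacetimidate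
Product: 12 benzyl 4-[(1S,2R)-1-{[4-(benzyloxy)-3-methoxybenzyl]oxy}-2-{[(tert-butyldiphenylsilyl)oxy]methyl}but-3-yn-1-yl]-2,6-dimethoxyphenyl carbonate
Conditions: CSA (10 mol%), CH2Cl2, 0 °C to rt
Reagents that add atoms: none
Why: Acid-catalysed trichloroacetimidate benzylation should transfer the electron-rich benzyl group to the secondary hydroxyl without base (so the aryl carbonate and the terminal alkyne survive) and without breaking the C1–O bond, whose ionisation is suppressed by the acyloxy-substituted ring, so C1 stays S.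

Step 9
Reactants: 12 benzyl 4-[(1S,2R)-1-{[4-(benzyloxy)-3-methoxybenzyl]oxy}-2-{[(tert-butyldiphenylsilyl)oxy]methyl}but-3-yn-1-yl]-2,6-dimethoxyphenyl carbonate
Product: 14 benzyl 4-[(2S,3R)-4-[4-(benzyloxy)-3-methoxybenzyl]-3-{[(tert-butyldiphenylsilyl)oxy]methyl}-2,3-dihydrofuran-2-yl]-2,6-dimethoxyphenyl carbonate, via cyclic oxonium vinylgold species 13 (not isolated)
Conditions: Ph3PAuNTf2 (5 mol%), 4 Å MS, CH2Cl2 (0.02 M), −20 °C to rt
Reagents that add atoms: none
Why: Proposed new method: cationic monovalent gold should π-activate the terminal alkyne of 12, the ether oxygen should attack the terminal alkyne carbon in a 5-endo-dig closure (the only ring this step closes) to give the cyclic oxonium vinylgold species 13, and the 4-benzyloxy-3-methoxybenzyl group should then leave oxygen as a stabilised benzylic cation and be recaptured by the gold-bearing carbon (a formal 1,3 shift from O to C), loss of gold restoring the enol ether. The closest known reaction types are the PtCl2- or gold-catalysed carboalkoxylation of ortho-alkynylphenyl benzyl and para-methoxybenzyl ethers to 3-benzylbenzofurans and the gold-catalysed 5-endo-dig cycloisomerisation of terminal homopropargylic alcohols; their union on an aliphatic homopropargylic ether is not established. No stereocentre is created: C2 and C3 of the ring are carried over from 12, because the C–O bond at the aryl-bearing carbon is never broken. Three selectivities are needed: attack by the benzylic ether oxygen and not by the silyl ether oxygen (the bulky, weakly basic TBDPS ether can at most add reversibly); cleavage of the O–CH2 bond of the vanillyl group and not of the O–CH bond at the syringyl carbon (the carbonate makes the syringyl ring electron-poor, whereas the migrating ring keeps a para-alkoxy donor); and delivery of the benzyl cation to the vinylgold carbon and not to an arene (favoured by the contact ion pair, low temperature and dilution).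

Step 10
Reactants: 14 benzyl 4-[(2S,3R)-4-[4-(benzyloxy)-3-methoxybenzyl]-3-{[(tert-butyldiphenylsilyl)oxy]methyl}-2,3-dihydrofuran-2-yl]-2,6-dimethoxyphenyl carbonate
Product: 15 4-[(2S,3R,4R)-3-{[(tert-butyldiphenylsilyl)oxy]methyl}-4-(4-hydroxy-3-methoxybenzyl)tetrahydrofuran-2-yl]-2,6-dimethoxyphenol
Conditions: H2 (1 atm), Pd/C (10 wt%), EtOAc, rt
Reagents that add atoms: none
Why: Heterogeneous syn-hydrogenation of the trisubstituted enol ether from the face opposite the adjacent CH2OTBDPS group at C3 should set C4 (R) with the benzyl group cis to the silyloxymethyl arm, while the same catalyst hydrogenolyses the benzyl ether and the benzyl carbonate (with loss of CO2).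

Step 11
Reactants: 15 4-[(2S,3R,4R)-3-{[(tert-butyldiphenylsilyl)oxy]methyl}-4-(4-hydroxy-3-methoxybenzyl)tetrahydrofuran-2-yl]-2,6-dimethoxyphenol
Product: 16 4-[(2S,3R,4R)-4-(4-hydroxy-3-methoxybenzyl)-3-(hydroxymethyl)tetrahydrofuran-2-yl]-2,6-dimethoxyphenol (5-methoxylariciresinol)
Conditions: TBAF, AcOH, THF, 0 °C to rt
Reagents that add atoms: none
Why: Fluoride-mediated desilylation, buffered with acetic acid so that the phenols are not held as phenoxides, should release the primary alcohol.

Step 12
Reactants: 16 5-methoxylariciresinol; 17 (E)-ferulic acid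
Product: 18 [(2S,3R,4R)-2-(4-hydroxy-3,5-dimethoxyphenyl)-4-(4-hydroxy-3-methoxybenzyl)tetrahydrofuran-3-yl]methyl (E)-3-(4-hydroxy-3-methoxyphenyl)prop-2-enoate (target)
Conditions: PPh3, DIAD, THF, 0 °C to rt
Reagents that add atoms: none
Why: Mitsunobu esterification should activate only the aliphatic primary hydroxyl as its oxyphosphonium, and the carboxylate, far more acidic than any of the three phenols, should be the nucleophile, so the ester forms without phenol protection and with the E alkene untouched.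

Compound list
1 | (R)-2,2-dimethyl-1,3-dioxolane-4-carbaldehyde | O=C[C@H]1COC(C)(C)O1 | starting material
2 | (S)-4-ethynyl-2,2-dimethyl-1,3-dioxolane | C#C[C@H]1COC(C)(C)O1 | intermediate
3 | (S)-but-3-yne-1,2-diol | C#C[C@H](O)CO | intermediate
4 | (S)-1-[(tert-butyldiphenylsilyl)oxy]but-3-yn-2-ol | C#C[C@H](O)CO[Si](c1ccccc1)(c1ccccc1)C(C)(C)C | intermediate
5 | (S)-1-[(tert-butyldiphenylsilyl)oxy]but-3-yn-2-yl methanesulfonate | C#C[C@H](OS(C)(=O)=O)CO[Si](c1ccccc1)(c1ccccc1)C(C)(C)C | intermediate
6 | syringaldehyde (4-hydroxy-3,5-dimethoxybenzaldehyde) | COc1cc(C=O)cc(OC)c1O | starting material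
7 | benzyl 4-formyl-2,6-dimethoxyphenyl carbonate | COc1cc(C=O)cc(OC)c1OC(=O)OCc1ccccc1 | intermediate
8 | ethyl[(P)-4-(tert-butyldiphenylsilyloxy)buta-1,2-dien-1-yl]zinc | CC[Zn]C([H])=[C@@]=C([H])CO[Si](c1ccccc1)(c1ccccc1)C(C)(C)C | intermediate (not isolated)
9 | benzyl 4-[(1S,2R)-2-{[(tert-butyldiphenylsilyl)oxy]methyl}-1-hydroxybut-3-yn-1-yl]-2,6-dimethoxyphenyl carbonate | COc1cc(cc(OC)c1OC(=O)OCc1ccccc1)[C@@H](O)[C@@H](CO[Si](c1ccccc1)(c1ccccc1)C(C)(C)C)C#C | intermediate
10 | 4-(benzyloxy)-3-methoxybenzyl alcohol | COc1cc(CO)ccc1OCc1ccccc1 | starting material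
11 | 4-(benzyloxy)-3-methoxybenzyl 2,2,2-trichloroacetimidate | COc1cc(COC(=N)C(Cl)(Cl)Cl)ccc1OCc1ccccc1 | intermediate
12 | benzyl 4-[(1S,2R)-1-{[4-(benzyloxy)-3-methoxybenzyl]oxy}-2-{[(tert-butyldiphenylsilyl)oxy]methyl}but-3-yn-1-yl]-2,6-dimethoxyphenyl carbonate | COc1cc(cc(OC)c1OC(=O)OCc1ccccc1)[C@@H](OCc1ccc(OCc2ccccc2)c(OC)c1)[C@@H](CO[Si](c1ccccc1)(c1ccccc1)C(C)(C)C)C#C | intermediate
13 | (2S,3R)-1-[4-(benzyloxy)-3-methoxybenzyl]-2-aryl-3-(silyloxymethyl)-4-[(triphenylphosphine)gold]-2,3-dihydrofuran-1-ium bis(trifluoromethylsulfonyl)amide | COc1cc(cc(OC)c1OC(=O)OCc1ccccc1)[C@H]1[O+](Cc2ccc(OCc3ccccc3)c(OC)c2)C=C([Au-][P+](c2ccccc2)(c2ccccc2)c2ccccc2)[C@@H]1CO[Si](c1ccccc1)(c1ccccc1)C(C)(C)C.FC(F)(F)S(=O)(=O)[N-]S(=O)(=O)C(F)(F)F | intermediate (not isolated)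
14 | benzyl 4-[(2S,3R)-4-[4-(benzyloxy)-3-methoxybenzyl]-3-{[(tert-butyldiphenylsilyl)oxy]methyl}-2,3-dihydrofuran-2-yl]-2,6-dimethoxyphenyl carbonate | COc1cc(cc(OC)c1OC(=O)OCc1ccccc1)[C@H]1OC=C(Cc2ccc(OCc3ccccc3)c(OC)c2)[C@@H]1CO[Si](c1ccccc1)(c1ccccc1)C(C)(C)C | intermediate
15 | 4-[(2S,3R,4R)-3-{[(tert-butyldiphenylsilyl)oxy]methyl}-4-(4-hydroxy-3-methoxybenzyl)tetrahydrofuran-2-yl]-2,6-dimethoxyphenol | COc1cc(cc(OC)c1O)[C@H]1OC[C@H](Cc2ccc(O)c(OC)c2)[C@@H]1CO[Si](c1ccccc1)(c1ccccc1)C(C)(C)C | intermediate
16 | 4-[(2S,3R,4R)-4-(4-hydroxy-3-methoxybenzyl)-3-(hydroxymethyl)tetrahydrofuran-2-yl]-2,6-dimethoxyphenol (5-methoxylariciresinol) | COc1cc(cc(OC)c1O)[C@H]1OC[C@H](Cc2ccc(O)c(OC)c2)[C@@H]1CO | intermediate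
17 | (E)-ferulic acid | COc1cc(/C=C/C(=O)O)ccc1O | starting material
18 | [(2S,3R,4R)-2-(4-hydroxy-3,5-dimethoxyphenyl)-4-(4-hydroxy-3-methoxybenzyl)tetrahydrofuran-3-yl]methyl (E)-3-(4-hydroxy-3-methoxyphenyl)prop-2-enoate | COc1cc(/C=C/C(=O)OC[C@H]2[C@@H](Cc3ccc(O)c(OC)c3)CO[C@@H]2c2cc(OC)c(O)c(OC)c2)ccc1O | target

Total step count: 12. Longest linear sequence: 10 steps (1, 2, 3, 4, 6, 8, 9, 10, 11, 12).

Steps most likely to fail

Step 9 (gold-catalysed cyclisation with O-to-C benzyl shift). What may go wrong: escape of the benzylic cation from the ion pair followed by arene alkylation or oligomerisation, protodeauration of the vinylgold without benzyl transfer, competing reversible engagement of the catalyst by the silyl ether, or ionisation at the aryl-bearing carbon with loss of configuration. Fallback with known chemistry, setting out from 9 and coming back at 14 (steps 7 and 8 are then not needed): tungsten-vinylidene-mediated endo-cycloisomerisation of alkynol 9 (W(CO)6, Et3N, THF, hν 350 nm) should form the same O1–C5 bond and give benzyl 4-[(2S,3R)-3-{[(tert-butyldiphenylsilyl)oxy]methyl}-2,3-dihydrofuran-2-yl]-2,6-dimethoxyphenyl carbonate F1. Bromine addition to the enol ether at −78 °C should give the 4,5-dibromotetrahydrofuran F2 (not isolated), from which Et3N removes HBr to leave the 4-bromo-2,3-dihydrofuran F3. Negishi coupling of F3 with [4-(benzyloxy)-3-methoxybenzyl]zinc chloride F4 (from the commercial benzyl chloride, zinc dust and LiCl) under Pd(PPh3)4 in THF should give 14.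

Step 6 (propargylation). What may go wrong: β-elimination of the silyloxy group from the propargylzinc tautomer of 8 before it is trapped, or weak anti/syn discrimination with the aromatic aldehyde. Fallback, setting out from 5 and 7 and coming back at 9: copper-catalysed anti-SN2' borylation of 5 (CuCl, Xantphos, KOtBu, B2pin2, THF) should give the configurationally stable (P)-allenylboronic acid pinacol ester F5, which has no metallotropic pathway to elimination. Allenylboration of 7 through a closed six-membered transition state, catalysed by a matched BINOL-derived chiral phosphoric acid in toluene, should give anti alcohol 9 after hydrolysis of the borate.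

Step 10 (hydrogenation). What may go wrong: insufficient facial discrimination in the addition of hydrogen to the enol ether, or hydrogenolysis of the benzylic C2–O1 bond once the syringyl phenol is free. Fallback, setting out from 14 and coming back at 15: ionic hydrogenation (Et3SiH, CF3CO2H, CH2Cl2, −78 °C), in which kinetic protonation at C4 anti to the silyloxymethyl group is followed by hydride delivery to the C5 oxocarbenium ion, should give the fully protected tetrahydrofuran benzyl 4-[(2S,3R,4R)-4-[4-(benzyloxy)-3-methoxybenzyl]-3-{[(tert-butyldiphenylsilyl)oxy]methyl}tetrahydrofuran-2-yl]-2,6-dimethoxyphenyl carbonate F6 while the carbonate keeps C2–O1 from ionising. A short, separately monitored hydrogenolysis (H2, Pd(OH)2/C, EtOAc) should then remove the benzyl ether and the benzyl carbonate to give 15.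

Further compounds
F1 | step 9 | benzyl 4-[(2S,3R)-3-{[(tert-butyldiphenylsilyl)oxy]methyl}-2,3-dihydrofuran-2-yl]-2,6-dimethoxyphenyl carbonate | COc1cc(cc(OC)c1OC(=O)OCc1ccccc1)[C@H]1OC=C[C@@H]1CO[Si](c1ccccc1)(c1ccccc1)C(C)(C)C
F2 | step 9 | benzyl 4-[(2S,3R)-4,5-dibromo-3-{[(tert-butyldiphenylsilyl)oxy]methyl}tetrahydrofuran-2-yl]-2,6-dimethoxyphenyl carbonate (trans dibromide, C4 and C5 not defined, not isolated) | COc1cc(cc(OC)c1OC(=O)OCc1ccccc1)[C@H]1OC(Br)C(Br)[C@@H]1CO[Si](c1ccccc1)(c1ccccc1)C(C)(C)C
F3 | step 9 | benzyl 4-[(2S,3R)-4-bromo-3-{[(tert-butyldiphenylsilyl)oxy]methyl}-2,3-dihydrofuran-2-yl]-2,6-dimethoxyphenyl carbonate | COc1cc(cc(OC)c1OC(=O)OCc1ccccc1)[C@H]1OC=C(Br)[C@@H]1CO[Si](c1ccccc1)(c1ccccc1)C(C)(C)C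
F4 | step 9 | [4-(benzyloxy)-3-methoxybenzyl]zinc chloride | Cl[Zn]Cc1ccc(OCc2ccccc2)c(OC)c1
F5 | step 6 | 2-[(P)-4-(tert-butyldiphenylsilyloxy)buta-1,2-dien-1-yl]-4,4,5,5-tetramethyl-1,3,2-dioxaborolane | CC1(C)OB(OC1(C)C)C([H])=[C@@]=C([H])CO[Si](c1ccccc1)(c1ccccc1)C(C)(C)C
F6 | step 10 | benzyl 4-[(2S,3R,4R)-4-[4-(benzyloxy)-3-methoxybenzyl]-3-{[(tert-butyldiphenylsilyl)oxy]methyl}tetrahydrofuran-2-yl]-2,6-dimethoxyphenyl carbonate | COc1cc(cc(OC)c1OC(=O)OCc1ccccc1)[C@H]1OC[C@H](Cc2ccc(OCc3ccccc3)c(OC)c2)[C@@H]1CO[Si](c1ccccc1)(c1ccccc1)C(C)(C)C
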